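The runs are simulated from invented constants; scatter was added.

Early times are out of reach: by the first winter reading, at 1.04 d, the starting material already reads 1.0%, and the later readings hold within the scatter. So the runs give you end amounts, not rates, and you treat the two nucleophiles as you would competing substrates.

in all of them: starting material 0.30 M
- midnight: first nucleophile 0.39 M; second nucleophile 0.19 M; capture agent 0.090 M; run made earlier
- winter: first nucleophile 0.39 M; second nucleophile 0.43 M; capture agent 0.090 M; run made earlier
- autumn: first nucleophile 0.58 M; second nucleophile 0.285 M; capture agent 0.090 M; run made earlier
- flask: first nucleophile 0.390 M; second nucleophile 0.285 M; capture agent 0.0900 M; time 15 d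

| run | time / d | starting material / % | target / % | other capture product / % |
|---|---|---|---|---|
| midnight | 2.50 | 0.5 | 49.4 | 51.8 |
| midnight | 5.00 | 0 | 48.9 | 51.1 |
| midnight | 8.00 | 0.5 | 48.8 | 51.4 |
| midnight | 10.0 | 0.6 | 49.0 | 52.1 |
| midnight | 12.0 | 0 | 49.2 | 49.9 |
| winter | 1.04 | 1.0 | 25.0 | 75.3 |
| winter | 1.67 | 0 | 25.7 | 75.2 |
| winter | 3.00 | 0 | 24.7 | 76.4 |
| winter | 6.00 | 0 | 26.1 | 75.9 |
| winter | 12.0 | 0 | 24.1 | 74.2 |
| autumn | 1.04 | 0 | 43.2 | 56.9 |
| autumn | 3.00 | 1.6 | 42.8 | 57.6 |
| autumn | 6.00 | 1.6 | 43.8 | 57.7 |
| autumn | 8.00 | 0 | 43.3 | 57.5 |
| autumn | 12.0 | 0.1 | 43.2 | 57.9 |

(scatter of a reading: 1 percentage point)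

- the earlier runs were read with a standard deviation of 1 percentage point
- the reaction counts as stopped when no species that holds the starting material changes by six tenths of a point or more over the second half of the time

- why nothing more happens at 15 d, or that something still does (all of the starting material has reacted / the first nucleophile has run out first / the second nucleophile has run out first / it is still moving)
- how much of the starting material has reacted by 15 d
- how much target there is at 15 d, in percent of the starting material charged
- how much other capture product there is at 15 d, in percent of the starting material charged

Let each product cost one molecule of its nucleophile, with d[other capture product]/d[target] = S[second nucleophile]/[first nucleophile]. Then S = ln([second nucleophile]end/charge) / ln([first nucleophile]end/charge). The averaged readings give 3.50 for midnight, 3.48 for winter and 3.67 for autumn. Their mean, 3.55, is the selectivity factor, the preference for second nucleophile over first at equal concentrations.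

In the flask, second nucleophile is the smaller charge, and the two nucleophiles together exceed the starting material. You therefore take conversion as complete, and [second nucleophile] is its charge minus [other capture product]. From below, the midnight run, with less second nucleophile and otherwise equal charges, read 51.3% other capture product. From above, unworn charges give 72.2%, a ceiling, since S is above 1 and second nucleophile wears proportionally faster. To tighten this, an end at 62.5% needs S = 3.15, and one at 66.7% needs 4.08. The reading lies between them, and interpolation gives 64.3%.

The forecast, reading “competing capture of a common intermediate”, says all of the starting material has reacted, with 100% conversion, 36% target (34% to 38%) and 64% other capture product (62% to 66%), a central value above 62.5% and below 66.7%.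

The flask gives: all of the starting material has reacted, with 100% conversion, 35.2% target and 64.6% other capture product, against your 64.3%.

    second nucleophile + open intermediate → other capture product (k = 0.140 L mol⁻¹ min⁻¹)
    open intermediate + capture agent → trapped intermediate (k = 5.60 × 10⁻⁴ L mol⁻¹ min⁻¹)
    target → over-reaction product (k = 1.60 × 10⁻⁷ min⁻¹)
    first nucleophile + open intermediate → target (k = 0.0390 L mol⁻¹ min⁻¹)
    starting material → open intermediate (k = 0.00830 min⁻¹)

Target stays at 35.2% in this flask because second nucleophile captures the open intermediate: the run without that step gives 99.0% target. Now take a neighbour flask, with 0.16 M of first nucleophile. An end at 75.0% other capture product needs S = 2.46, and one at 80.0% needs 3.93, so 3.55 interpolates to 78.7%. The computed neighbour flask gives 79.0% other capture product and 20.8% target.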